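4 questions stand on 3 flasks that differ in the nucleophile charged.

    electrophile + nucleophile → acid set free + target (k1 = 0.021 M⁻¹ s⁻¹)
    nucleophile + acid set free ⇌ protonated nucleophile, settled at all times (K2 = 18000 M⁻¹)
    acid set free + free base ⇌ salt of the base, settled at all times (K3 = 3.2 × 10⁵ M⁻¹)
    crystals ⇌ target, rate k4*(cs4 - [target]) while solid is left; crystals form when [target] > cs4 (cs4 = 0.052 M, k4 = 0.0079 s⁻¹)
    solid base ⇌ free base, rate k5*(cs5 - [free base]) while solid is left; crystals form when [free base] > cs5 (cs5 = 38 mM, k5 = 2.1 × 10⁻⁴ s⁻¹)
    electrophile → decomposition product (k6 = 1.3 × 10⁻⁶ s⁻¹)

| setting | east | north-east | south-east |
|---|---|---|---|
| electrophile | 0.10 M | 0.10 M | 0.10 M |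
| nucleophile | 1.10 equiv | 2.20 equiv | 4.40 equiv |
| solid base | 0.500 equiv | 0.500 equiv | 0.500 equiv |
| time | 6.0 h | 6.0 h | 6.0 h |

1. part of the electrophile that has reacted at the end, east
2. part of the electrophile that has reacted at the end, north-east
3. part of the electrophile that has reacted at the end, south-east
4. what raising the equivalents of nucleophile from its lowest to its highest value here does to the part of the electrophile that has reacted (changes below 5 percentage points count as none) (it rises / it falls / no change)

- for target the crystals are counted in
- as a solid, counted per litre of solution: crystals, solid base
- at the start none of the solid base is in solution
- run time (east): 6.0 h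

East looks certain to finish: its nucleophile stands at 1.10 equiv, and coupling has a half-life of 5.00 min, far shorter than the 6.0 h of the run. Yet the reckoning by hand stops east near 80.0% of its electrophile.

Each coupling consumes one nucleophile and sets free one acid, and that acid occupies a second place, on another nucleophile or on a free base. The equilibrium constant of the nucleophile's protonation times its starting concentration is 2000, so the acid stays bound. Half the equivalents of nucleophile and base together is therefore the stall point: the part of the electrophile that can couple before free nucleophile falls to traces.

The charge of solid base, 50.0 mM, is more than its solubility of 38 mM, so the reckoning counts it in full in east on the assumption that acid keeps taking up free base as salt, with an equilibrium constant larger than the nucleophile's. At its fastest dissolving rate the base needs at least 1.74 h, shorter than the run, so the time allowed does not rule that assumption out. Decomposition, with a half-life of 150 h, is slow against the run. East should thus end slightly above its stall point. North-east and south-east have stall points of 135% and 245%, beyond the whole charge, so there the electrophile is the limiting reagent and should be consumed. The part reacted should rise by about 20 percentage points.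

The forecast gives 83% for east, within 81% to 85%, then 100% and 100%, and for the trend, it rises. Its ground is the same count, “each coupling uses two sites”, but its east figure lies 3 points above the stall point reckoned here.

The simulation gives 83.1%, 100% and 100%; the trend is it rises, by 17 points. East ends 3.1 points above its stall point. South-east, recharged with 1.10 equiv of nucleophile, has its stall point lowered from 245% to 80.0%. That neighbouring flask reacts 83.1% of its electrophile and holds 82.4% as target. Of its charges, 17% of the electrophile, 0.27% of the nucleophile and 0.061% of the solid base remain.

The constants are made up; the run is a simulation.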